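**Plan**

- Ring B carries C1' (bonded to C3), oxygen at C2' and C4', the prenyl carbon at C3' between them, and hydrogen at C5' and C6'. A vinylketene–siloxyalkyne benzannulation gives exactly this 1,2,3,4-pattern, so the retrosynthesis first cuts C1'–C2', C2'–C3', C4'–C5' and C5'–C6'.
- This leaves a chroman-3-yl (E)-diazo enone (supplying C1', C6', C5', C2') and a prenyl triisopropylsiloxyalkyne (C3', C4'). The enone is then cut at its C=C bond (Wittig) and at the C8–CHO bond (Vilsmeier–Haack).
- The pyran ring is cut last, at O1–C2 and C3–C4 (salicylaldehyde plus acrylonitrile).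
- Forward: pyran ring fused to ring A, then the C3 stereocenter, the C8 formyl group, unmasking and protection of 7-OH, the side chain and the diazo group. Ring B is formed last and a single deprotection step follows.
- The only stereocenter, C3, is set by Ru(OAc)2[(R)-BINAP] hydrogenation of the 2H-chromene-3-carboxylic acid (3S; it is 3R in the target only because the CIP priorities change) and is not enolised afterwards.

Key step: step 14

Assumption: the sense of induction in step 3 is taken by analogy from (E)-2-alkylcinnamic acids, for which the (R)-BINAP complex should deliver the (3S)-acid; if the opposite face is hydrogenated, the (S)-ligand is used instead.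

**Route**

Step 1
Reactants: 1 2-hydroxy-4,6-dimethoxybenzaldehyde; 2 acrylonitrile
Product: 3 5,7-dimethoxy-2H-chromene-3-carbonitrile
Conditions: DABCO (0.3 equiv), neat acrylonitrile (5 equiv), 80 °C
Reagents that add atoms: none
Why: DABCO-mediated Baylis–Hillman/oxa-Michael annulation, in which the phenol oxygen adds to the beta-carbon of acrylonitrile (O1–C2), the alpha-carbon condenses with the aldehyde (C3–C4) and water is lost, is the standard entry to 2H-chromene-3-carbonitriles from salicylaldehydes.

Step 2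
Reactants: 3 5,7-dimethoxy-2H-chromene-3-carbonitrile
Product: 4 5,7-dimethoxy-2H-chromene-3-carboxylic acid
Conditions: 10% aq. NaOH, EtOH, reflux; then aq. HCl
Reagents that add atoms: sodium hydroxide, [Na+].[OH-]; water, O
Why: Alkaline hydrolysis of the conjugated nitrile gives the carboxylic acid, and the chromene double bond and the aryl methyl ethers are inert to aqueous hydroxide.

Step 3
Reactants: 4 5,7-dimethoxy-2H-chromene-3-carboxylic acid
Product: 5 (3S)-5,7-dimethoxychroman-3-carboxylic acid
Conditions: H2 (50 bar), Ru(OAc)2[(R)-BINAP] (1 mol %), MeOH, 30 °C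
Reagents that add atoms: none
Why: Carboxylate-directed asymmetric hydrogenation of a trisubstituted alpha,beta-unsaturated acid with a Ru–BINAP dicarboxylate is well documented for (E)-2-alkylcinnamic-type acids, and ligand-controlled delivery of H2 to one face of C3=C4 should set C3 as S.

Step 4
Reactants: 5 (3S)-5,7-dimethoxychroman-3-carboxylic acid
Product: 6 methyl (3S)-5,7-dimethoxychroman-3-carboxylate
Conditions: MeOH, H2SO4 (cat.), 60 °C
Reagents that add atoms: methanol, CO
Why: Fischer esterification makes the carboxyl group inert to the Vilsmeier reagent, and the acid-catalysed conditions should not enolise the ester, so C3 is untouched.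

Step 5
Reactants: 6 methyl (3S)-5,7-dimethoxychroman-3-carboxylate
Product: 8 methyl (3S)-8-formyl-5,7-dimethoxychroman-3-carboxylate, via C8 iminium salt 7 (not isolated)
Conditions: POCl3 (1.3 equiv), DMF, 0 → 50 °C; then aq. NaOAc
Reagents that add atoms: N,N-dimethylformamide, CN(C)C=O (formyl carbon); water, O (formyl oxygen)
Why: Vilsmeier–Haack formylation of a phloroglucinol-type arene should favour C8, next to the tied-back ring oxygen, over C6 between two methoxy groups, as in 5,7-dialkoxyflavans, and the first formyl group deactivates the ring against a second.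

Step 6
Reactants: 8 methyl (3S)-8-formyl-5,7-dimethoxychroman-3-carboxylate
Product: 9 methyl (3S)-8-formyl-7-hydroxy-5-methoxychroman-3-carboxylate
Conditions: BCl3 (1.2 equiv), CH2Cl2, –78 → 0 °C; aq. work-up
Reagents that add atoms: none
Why: Chelation-controlled ether cleavage, in which BCl3 bound between the formyl oxygen and the ortho 7-OMe delivers chloride to that methyl group, should leave the para 5-OMe, the ester and the slower-reacting ring O–CH2 bond intact.

Step 7
Reactants: 9 methyl (3S)-8-formyl-7-hydroxy-5-methoxychroman-3-carboxylate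
Product: 10 methyl (3S)-8-formyl-5-methoxy-7-(triisopropylsilyloxy)chroman-3-carboxylate
Conditions: i-Pr3SiOTf, 2,6-lutidine, CH2Cl2, 0 °C → rt
Reagents that add atoms: triisopropylsilyl trifluoromethanesulfonate, CC(C)[Si](OS(=O)(=O)C(F)(F)F)(C(C)C)C(C)C
Why: The silyl triflate silylates the hydrogen-bonded phenol, and the bulky aryl silyl ether should tolerate the acid, hydride, base and light of steps 8 to 14 and fall together with the second silyl group in step 15.

Step 8
Reactants: 10 methyl (3S)-8-formyl-5-methoxy-7-(triisopropylsilyloxy)chroman-3-carboxylate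
Product: 11 methyl (3S)-8-(1,3-dioxan-2-yl)-5-methoxy-7-(triisopropylsilyloxy)chroman-3-carboxylate
Conditions: Me3SiO(CH2)3OSiMe3 (1.5 equiv), Me3SiOTf (5 mol %), CH2Cl2, –78 → –20 °C
Reagents that add atoms: 1,3-bis(trimethylsilyloxy)propane, C[Si](C)(C)OCCCO[Si](C)(C)C
Why: Silyl-triflate-catalysed silyl-transfer acetalisation works at low temperature on hindered aryl aldehydes without water or protic acid, so the aryl silyl ether and the ester with its alpha stereocenter should survive.

Step 9
Reactants: 11 methyl (3S)-8-(1,3-dioxan-2-yl)-5-methoxy-7-(triisopropylsilyloxy)chroman-3-carboxylate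
Product: 12 [(3R)-8-(1,3-dioxan-2-yl)-5-methoxy-7-(triisopropylsilyloxy)chroman-3-yl]methanol
Conditions: i-Bu2AlH (2.5 equiv), CH2Cl2, –78 → 0 °C; aq. potassium sodium tartrate (KNaC4H4O6)
Reagents that add atoms: none
Why: Complete reduction of the methyl ester by the aluminium hydride leaves the acetal and the aryl silyl ether alone and does not enolise C3 (the descriptor becomes R by priority change only).

Step 10
Reactants: 12 [(3R)-8-(1,3-dioxan-2-yl)-5-methoxy-7-(triisopropylsilyloxy)chroman-3-yl]methanol
Product: 14 (E)-4-[(3R)-8-(1,3-dioxan-2-yl)-5-methoxy-7-(triisopropylsilyloxy)chroman-3-yl]but-3-en-2-one, via chroman-3-carbaldehyde 13 (not isolated)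
Conditions: Dess–Martin periodinane, pyridine, CH2Cl2, 0 °C → rt; then Ph3P=CHC(O)CH3 (2.5 equiv), 40 °C
Reagents that add atoms: 1-(triphenylphosphoranylidene)propan-2-one, CC(=O)C=P(c1ccccc1)(c1ccccc1)c1ccccc1
Why: Buffered Dess–Martin oxidation followed in the same flask by Wittig olefination with the stabilised acetonyl ylide should give the (E)-enone while the epimerisable alpha-branched aldehyde is neither isolated nor exposed to strong base.

Step 11
Reactants: 14 (E)-4-[(3R)-8-(1,3-dioxan-2-yl)-5-methoxy-7-(triisopropylsilyloxy)chroman-3-yl]but-3-en-2-one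
Product: 16 (E)-1-diazo-4-[(3R)-8-(1,3-dioxan-2-yl)-5-methoxy-7-(triisopropylsilyloxy)chroman-3-yl]but-3-en-2-one, via trifluoroacetyl enone 15 (not isolated)
Conditions: LiN(SiMe3)2, THF, –78 °C; CF3CO2CH2CF3; AcOH quench; then MsN3, Et3N, H2O (1 equiv), MeCN, rt
Reagents that add atoms: methanesulfonyl azide, CS(=O)(=O)N=[N+]=[N-]; 2,2,2-trifluoroethyl trifluoroacetate, O=C(OCC(F)(F)F)C(F)(F)F (its trifluoroacetyl group stays only in 15)
Why: In this detrifluoroacetylative (Regitz-type) diazo transfer the kinetic alpha'-enolate of the methyl enone is trifluoroacetylated and the activated 1,3-dicarbonyl takes up the diazo group with loss of the trifluoroacetyl group, which is the standard way to alpha'-diazo enones and leaves the gamma C3–H alone.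

Step 12
Reactants: 17 prenyl bromide (1-bromo-3-methylbut-2-ene); 18 ethynylmagnesium bromide
Product: 19 5-methylhex-4-en-1-yne
Conditions: CuCl (5 mol %), THF, 0 → 50 °C
Reagents that add atoms: none
Why: Copper-catalysed coupling of an alkynyl Grignard reagent with a primary allylic bromide should occur mainly at the unsubstituted terminus and give the skipped enyne.

Step 13
Reactants: 19 5-methylhex-4-en-1-yne
Product: 22 triisopropyl[(5-methylhex-4-en-1-yn-1-yl)oxy]silane, via lithium acetylide 20 (not isolated), via lithium ynolate 21 (not isolated)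
Conditions: n-BuLi, THF, –78 °C; t-BuOOLi (from t-BuOOH + LiN(SiMe3)2), –78 → 0 °C; then i-Pr3SiOTf, –78 → 0 °C
Reagents that add atoms: tert-butyl hydroperoxide, CC(C)(C)OO (one oxygen atom); triisopropylsilyl trifluoromethanesulfonate, CC(C)[Si](OS(=O)(=O)C(F)(F)F)(C(C)C)C(C)C
Why: Oxidation of the lithium acetylide with lithium tert-butyl peroxide gives the ynolate, which the bulky silyl triflate silylates on oxygen, the usual one-flask preparation of triisopropylsiloxyalkynes; the trisubstituted alkene is inert to the nucleophilic peroxide.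

Step 14
Reactants: 16 (E)-1-diazo-4-[(3R)-8-(1,3-dioxan-2-yl)-5-methoxy-7-(triisopropylsilyloxy)chroman-3-yl]but-3-en-2-one; 22 triisopropyl[(5-methylhex-4-en-1-yn-1-yl)oxy]silane
Product: 27 6-[(3R)-8-(1,3-dioxan-2-yl)-5-methoxy-7-(triisopropylsilyloxy)chroman-3-yl]-2-(3-methylbut-2-en-1-yl)-3-(triisopropylsilyloxy)phenol, via vinylketene 23 (not isolated), via vinylcyclobutenone 24 (not isolated), via dienylketene 25 (not isolated), via cyclohexadienone 26 (not isolated)
Conditions: hν (300 nm), 22 (1.5 equiv), degassed ClCH2CH2Cl, rt; then 80 °C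
Reagents that add atoms: none
Why: Light expels N2 from 16 and the alkenyl group migrates to the carbene carbon (Wolff rearrangement, C5'–C6') to give vinylketene 23, whose ketene unit adds the electron-rich siloxyalkyne 22 in a regioselective [2+2] cycloaddition (C2'–C3' and C4'–C5'); vinylcyclobutenone 24 then opens on warming by four-electron electrocyclic cleavage to dienylketene 25, which closes to cyclohexadienone 26 and tautomerises to phenol 27. The closest known reaction type is the photochemical-Wolff variant of the Danheiser benzannulation with triisopropylsiloxyalkynes, which gives 2-alkyl-3-silyloxyphenols. Ring B is closed by thermal six-electron electrocyclisation of 25, forming C1'–C2', after the four-membered ring from the [2+2] step has opened. No stereocenter is created in the product, since the sp3 ring carbons of 24 and 26 vanish on aromatisation, and C3, only allylic to the reacting pi system, should keep its R configuration. The step needs the nucleophilic, prenyl-bearing alkyne carbon to bond to the ketene carbonyl carbon; the polarisation of the ynol ether secures this and so places prenyl between the free 2'-OH and the 4'-silyloxy group, while the (E)-alkene carbon bearing the chroman becomes C1'. The ynol ether should also outcompete the isolated prenyl alkene as ketene partner.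

Step 15
Reactants: 27 6-[(3R)-8-(1,3-dioxan-2-yl)-5-methoxy-7-(triisopropylsilyloxy)chroman-3-yl]-2-(3-methylbut-2-en-1-yl)-3-(triisopropylsilyloxy)phenol
Product: 29 (3R)-3-[2,4-dihydroxy-3-(3-methylbut-2-en-1-yl)phenyl]-7-hydroxy-5-methoxychroman-8-carbaldehyde (target), via desilylated acetal 28 (not isolated)
Conditions: n-Bu4NF (3 equiv), THF, 0 °C, argon; then 1 M aq. HCl, rt
Reagents that add atoms: water, O
Why: Fluoride cleaves both aryl silyl ethers, and the freed 7-OH then lets the neighbouring electron-rich benzylic acetal hydrolyse under brief, mild aqueous acid that should leave the prenyl group and the resorcinol untouched.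

**Compound list**

1 | 2-hydroxy-4,6-dimethoxybenzaldehyde | COc1cc(O)c(C=O)c(OC)c1 | starting material
2 | acrylonitrile | C=CC#N | starting material
3 | 5,7-dimethoxy-2H-chromene-3-carbonitrile | N#CC1=Cc2c(OC)cc(OC)cc2OC1 | intermediate
4 | 5,7-dimethoxy-2H-chromene-3-carboxylic acid | OC(=O)C1=Cc2c(OC)cc(OC)cc2OC1 | intermediate
5 | (3S)-5,7-dimethoxychroman-3-carboxylic acid | COc1cc(OC)cc2c1C[C@H](C(=O)O)CO2 | intermediate
6 | methyl (3S)-5,7-dimethoxychroman-3-carboxylate | COc1cc(OC)cc2c1C[C@H](C(=O)OC)CO2 | intermediate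
7 | N-{[(3S)-5,7-dimethoxy-3-(methoxycarbonyl)chroman-8-yl]methylidene}-N-methylmethanaminium dichlorophosphate (C8 iminium salt, not isolated) | COc1cc(OC)c(C=[N+](C)C)c2c1C[C@H](C(=O)OC)CO2.[O-]P(=O)(Cl)Cl | intermediate
8 | methyl (3S)-8-formyl-5,7-dimethoxychroman-3-carboxylate | COc1cc(OC)c(C=O)c2c1C[C@H](C(=O)OC)CO2 | intermediate
9 | methyl (3S)-8-formyl-7-hydroxy-5-methoxychroman-3-carboxylate | COc1cc(O)c(C=O)c2c1C[C@H](C(=O)OC)CO2 | intermediate
10 | methyl (3S)-8-formyl-5-methoxy-7-(triisopropylsilyloxy)chroman-3-carboxylate | COc1cc(O[Si](C(C)C)(C(C)C)C(C)C)c(C=O)c2c1C[C@H](C(=O)OC)CO2 | intermediate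
11 | methyl (3S)-8-(1,3-dioxan-2-yl)-5-methoxy-7-(triisopropylsilyloxy)chroman-3-carboxylate | COc1cc(O[Si](C(C)C)(C(C)C)C(C)C)c(C3OCCCO3)c2c1C[C@H](C(=O)OC)CO2 | intermediate
12 | [(3R)-8-(1,3-dioxan-2-yl)-5-methoxy-7-(triisopropylsilyloxy)chroman-3-yl]methanol | COc1cc(O[Si](C(C)C)(C(C)C)C(C)C)c(C3OCCCO3)c2c1C[C@H](CO)CO2 | intermediate
13 | (3S)-8-(1,3-dioxan-2-yl)-5-methoxy-7-(triisopropylsilyloxy)chroman-3-carbaldehyde (not isolated) | COc1cc(O[Si](C(C)C)(C(C)C)C(C)C)c(C3OCCCO3)c2c1C[C@H](C=O)CO2 | intermediate
14 | (E)-4-[(3R)-8-(1,3-dioxan-2-yl)-5-methoxy-7-(triisopropylsilyloxy)chroman-3-yl]but-3-en-2-one | COc1cc(O[Si](C(C)C)(C(C)C)C(C)C)c(C3OCCCO3)c2c1C[C@H](/C=C/C(C)=O)CO2 | intermediate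
15 | (E)-6-[(3R)-8-(1,3-dioxan-2-yl)-5-methoxy-7-(triisopropylsilyloxy)chroman-3-yl]-1,1,1-trifluorohex-5-ene-2,4-dione (not isolated) | COc1cc(O[Si](C(C)C)(C(C)C)C(C)C)c(C3OCCCO3)c2c1C[C@H](/C=C/C(=O)CC(=O)C(F)(F)F)CO2 | intermediate
16 | (E)-1-diazo-4-[(3R)-8-(1,3-dioxan-2-yl)-5-methoxy-7-(triisopropylsilyloxy)chroman-3-yl]but-3-en-2-one | COc1cc(O[Si](C(C)C)(C(C)C)C(C)C)c(C3OCCCO3)c2c1C[C@H](/C=C/C(=O)C=[N+]=[N-])CO2 | intermediate
17 | prenyl bromide (1-bromo-3-methylbut-2-ene) | CC(C)=CCBr | starting material
18 | ethynylmagnesium bromide | C#C[Mg]Br | starting material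
19 | 5-methylhex-4-en-1-yne | CC(C)=CCC#C | intermediate
20 | lithium 5-methylhex-4-en-1-yn-1-ide (not isolated) | CC(C)=CCC#C[Li] | intermediate
21 | lithium 5-methylhex-4-en-1-yn-1-olate (not isolated) | CC(C)=CCC#CO[Li] | intermediate
22 | triisopropyl[(5-methylhex-4-en-1-yn-1-yl)oxy]silane | CC(C)=CCC#CO[Si](C(C)C)(C(C)C)C(C)C | intermediate
23 | (E)-4-[(3R)-8-(1,3-dioxan-2-yl)-5-methoxy-7-(triisopropylsilyloxy)chroman-3-yl]buta-1,3-dien-1-one (vinylketene, not isolated) | COc1cc(O[Si](C(C)C)(C(C)C)C(C)C)c(C3OCCCO3)c2c1C[C@H](/C=C/C=C=O)CO2 | intermediate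
24 | 4-{(E)-2-[(3R)-8-(1,3-dioxan-2-yl)-5-methoxy-7-(triisopropylsilyloxy)chroman-3-yl]ethenyl}-2-(3-methylbut-2-en-1-yl)-3-(triisopropylsilyloxy)cyclobut-2-en-1-one (mixture at the ring CH, not isolated) | COc1cc(O[Si](C(C)C)(C(C)C)C(C)C)c(C3OCCCO3)c2c1C[C@H](/C=C/C4C(=O)C(CC=C(C)C)=C4O[Si](C(C)C)(C(C)C)C(C)C)CO2 | intermediate
25 | (3E,5E)-6-[(3R)-8-(1,3-dioxan-2-yl)-5-methoxy-7-(triisopropylsilyloxy)chroman-3-yl]-2-(3-methylbut-2-en-1-yl)-3-(triisopropylsilyloxy)hexa-1,3,5-trien-1-one (dienylketene, not isolated) | COc1cc(O[Si](C(C)C)(C(C)C)C(C)C)c(C3OCCCO3)c2c1C[C@H](/C=C/C=C(/O[Si](C(C)C)(C(C)C)C(C)C)\C(CC=C(C)C)=C=O)CO2 | intermediate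
26 | 6-[(3R)-8-(1,3-dioxan-2-yl)-5-methoxy-7-(triisopropylsilyloxy)chroman-3-yl]-2-(3-methylbut-2-en-1-yl)-3-(triisopropylsilyloxy)cyclohexa-2,4-dien-1-one (mixture at C6 of the dienone, not isolated) | COc1cc(O[Si](C(C)C)(C(C)C)C(C)C)c(C3OCCCO3)c2c1C[C@H](C4C=CC(O[Si](C(C)C)(C(C)C)C(C)C)=C(CC=C(C)C)C4=O)CO2 | intermediate
27 | 6-[(3R)-8-(1,3-dioxan-2-yl)-5-methoxy-7-(triisopropylsilyloxy)chroman-3-yl]-2-(3-methylbut-2-en-1-yl)-3-(triisopropylsilyloxy)phenol | COc1cc(O[Si](C(C)C)(C(C)C)C(C)C)c(C3OCCCO3)c2c1C[C@H](c4ccc(O[Si](C(C)C)(C(C)C)C(C)C)c(CC=C(C)C)c4O)CO2 | intermediate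
28 | 4-[(3R)-8-(1,3-dioxan-2-yl)-7-hydroxy-5-methoxychroman-3-yl]-2-(3-methylbut-2-en-1-yl)benzene-1,3-diol (not isolated) | COc1cc(O)c(C3OCCCO3)c2c1C[C@H](c4ccc(O)c(CC=C(C)C)c4O)CO2 | intermediate
29 | (3R)-3-[2,4-dihydroxy-3-(3-methylbut-2-en-1-yl)phenyl]-7-hydroxy-5-methoxychroman-8-carbaldehyde (CNP0399843.1) | COc1cc(O)c(C=O)c2c1C[C@H](c1ccc(O)c(CC=C(C)C)c1O)CO2 | target

**Step count and risks**

Total step count: 15. Longest linear sequence: 13 steps (steps 1 to 11, 14 and 15, from compound 1); the siloxyalkyne branch adds 2 steps (12 and 13).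

Steps most likely to fail:

Step 14. The excited diazo enone may decay by E/Z isomerisation of the enone, carbene insertion or ketene dimerisation faster than it undergoes Wolff rearrangement and capture by the alkyne, and the electron-rich ring A chromophore may suffer secondary photolysis. The fallback generates the same vinylketene without light; it sets out from 16 and comes back at 27. Diazo enone 16 would be rearranged in the dark with catalytic PhCO2Ag and Et3N in aqueous THF (Arndt–Eistert-type Wolff rearrangement with water as trap) to (E)-4-[(3R)-8-(1,3-dioxan-2-yl)-5-methoxy-7-(triisopropylsilyloxy)chroman-3-yl]but-3-enoic acid F1. 1-Chloro-N,N,2-trimethylprop-1-en-1-amine would convert this under neutral conditions into (E)-4-[(3R)-8-(1,3-dioxan-2-yl)-5-methoxy-7-(triisopropylsilyloxy)chroman-3-yl]but-3-enoyl chloride F2. Slow addition of F2 to i-Pr2NEt and siloxyalkyne 22 in toluene should regenerate vinylketene 23 by dehydrochlorination, and the [2+2], ring-opening and electrocyclisation cascade via 24 should then give 27 on warming to 80 °C.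

Step 5. Electrophilic attack may occur at C6 as well as C8, two positions that are both flanked by oxygen, so that site selectivity is poor and the formyl regioisomers are carried forward together. The fallback installs the formyl carbon before the pyran ring exists, ortho to the only free phenol; it sets out from 1 and comes back at 8. Compound 1 would be formylated with MgCl2, Et3N and paraformaldehyde in MeCN (ortho-specific magnesium phenoxide formylation) to 2-hydroxy-4,6-dimethoxybenzene-1,3-dicarbaldehyde F3, whose two formyl groups are equivalent by symmetry, so either may enter the annulation. Methyl acrylate and DABCO would then give methyl 8-formyl-5,7-dimethoxy-2H-chromene-3-carboxylate F4, and LiOH in aqueous THF 8-formyl-5,7-dimethoxy-2H-chromene-3-carboxylic acid F5. Hydrogenation as in step 3 would give (3S)-8-formyl-5,7-dimethoxychroman-3-carboxylic acid F6, and esterification with Me3SiCHN2 in MeOH/toluene would return 8.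

Step 3. Enantioface discrimination on the electron-rich, trisubstituted chromene acid may be insufficient, or turnover slow, so that the acid is formed with low enantiomeric purity. The fallback replaces catalyst control by resolution; it sets out from 4 and comes back at 5. Acid 4 would be hydrogenated over Pd/C in EtOAc to racemic 5,7-dimethoxychroman-3-carboxylic acid F7. This would be crystallised from EtOH as 1-phenylethylammonium (3S)-5,7-dimethoxychroman-3-carboxylate F8 (using the amine enantiomer whose salt with the (3S)-acid is the less soluble one). Acidification of the purified salt with aqueous HCl would return 5.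

Further compounds
F1 | step 14 | (E)-4-[(3R)-8-(1,3-dioxan-2-yl)-5-methoxy-7-(triisopropylsilyloxy)chroman-3-yl]but-3-enoic acid | COc1cc(O[Si](C(C)C)(C(C)C)C(C)C)c(C3OCCCO3)c2c1C[C@H](/C=C/CC(=O)O)CO2
F2 | step 14 | (E)-4-[(3R)-8-(1,3-dioxan-2-yl)-5-methoxy-7-(triisopropylsilyloxy)chroman-3-yl]but-3-enoyl chloride | COc1cc(O[Si](C(C)C)(C(C)C)C(C)C)c(C3OCCCO3)c2c1C[C@H](/C=C/CC(=O)Cl)CO2
F3 | step 5 | 2-hydroxy-4,6-dimethoxybenzene-1,3-dicarbaldehyde | COc1cc(OC)c(C=O)c(O)c1C=O
F4 | step 5 | methyl 8-formyl-5,7-dimethoxy-2H-chromene-3-carboxylate | COC(=O)C1=Cc2c(OC)cc(OC)c(C=O)c2OC1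
F5 | step 5 | 8-formyl-5,7-dimethoxy-2H-chromene-3-carboxylic acid | OC(=O)C1=Cc2c(OC)cc(OC)c(C=O)c2OC1
F6 | step 5 | (3S)-8-formyl-5,7-dimethoxychroman-3-carboxylic acid | COc1cc(OC)c(C=O)c2c1C[C@H](C(=O)O)CO2
F7 | step 3 | racemic 5,7-dimethoxychroman-3-carboxylic acid | COc1cc(OC)cc2c1CC(C(=O)O)CO2
F8 | step 3 | 1-phenylethylammonium (3S)-5,7-dimethoxychroman-3-carboxylate (one amine enantiomer, its stereocenter left unspecified in the SMILES) | COc1cc(OC)cc2c1C[C@H](C(=O)[O-])CO2.CC([NH3+])c1ccccc1
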